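## Analysis of the target

Target 18 is made of two bicyclic halves joined by one methylene carbon. The locants used throughout are: chromone numbering without primes (ring A is the pyranone, ring B its benzene ring), 3,4-dihydroisocoumarin numbering with primes (ring C is the benzene ring, ring D the lactone), and C9 for the CH2 between C6 and C5'. The same locants are used for the acetophenone precursors, in which C4 is the ketone carbon and C3 its methyl group. The upper half is a 5-hydroxy-7-methoxy-2-methylchromone and the lower half a 6',8'-dihydroxy-3',7'-dimethyl-3',4'-dihydroisocoumarin. The only stereocentre is C3' (R), the carbinol carbon of ring D. It cannot enolise, has no partner to be matched with, and is best bought. The sensitive groups are the lactone and the pyranone (both opened by hydroxide or amines), the electron-rich diarylmethane, and three phenols, two of them hydrogen-bonded to carbonyl groups. The difficulty is twofold: ring C is hexasubstituted and ring B pentasubstituted, and ring A has to be annulated onto a ring B ketone flanked by two hydroxyls, O5 and O8a, where closure through the wrong one gives the 8-substituted chromone. The strategy rests on one feature: O5 and O6' are both ortho to C9, so a single silicon atom can join them in an eight-membered ring. No other pair of the four phenolic oxygens can be bridged, which leaves O8a as the only ring B hydroxyl that can carry the acetyl group and become O1.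

## Retrosynthetic reasoning

18 back to 16. The last operations only remove control elements. Cutting the acyl–O8' bond leads to acetate 17, and cutting the two Si–O bonds of 17 leads to the silylene-bridged chromone 16. Nothing in the skeleton changes, and both removals are mild enough for the lactone and the pyranone.

16 back to 14. Ring A is opened at O1–C2 and C2–C3. Both atoms of the C2 unit then sit as an acetyl group on O8a of acetophenone 14, next to the ketone whose methyl group is C3. This is the natural cut for a 2-methylchromone, because the forward reaction is an intramolecular acyl shift (giving diketone 15) followed by dehydrative closure. The cut is made with the tether in place because in 14 the hydroxyl on the other side of the ketone, O5, is bound to silicon. The forward step therefore has no choice of phenol.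

14 back to 11 and 12. The two acetates and then the two Si–O bonds are removed, giving silylene diol 13 and, before it, tetraphenol 11 and the silyl bis(triflate) 12. The tether must go on before the acetates so that acetylation can reach only O8a and O8'. The forward silylation has to find the single pair of hydroxyls that one silicon can span.

11 back to 8 and 9. The C6–C9 bond is cut. Ring B comes from the symmetrical acetophenone 9, whose two nucleophilic ring carbons are equivalent, so the benzylation has no regiochemical question. The electrophile is quinone methide 10, released from Mannich base 8. Making the electrophile on ring C and not on ring B is deliberate, because ring C has only one open position.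

8 back to 7. The C5'–C9 bond is cut. C5' is the only unsubstituted carbon of ring C in diphenol 7 and is activated by both hydroxyls, so aminomethylation can go nowhere else.

7 back to 4. The phenols are masked as methyl ethers in lactone 6. Ring D of 6 is opened at C1'–C8a' and C1'–O2', which removes the carbonyl carbon and leads to bromo alcohol 5, then to alcohol 4. The two open ring positions of 4 are equivalent, so the site of bromination is not in question, and the hydroxyl that closes the lactone is already in the side chain.

4 back to 1 and 2. The C4'–C4a' bond is cut to give the symmetrical aryl bromide 1 (through Grignard reagent 3) and epoxide 2. The epoxide brings C3' with its configuration, and opening at the terminal carbon does not touch it.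

## Alternatives that were turned down

Alternative 1: Ring C is cut at C4a'–C8a' and ring D at O2'–C1'. This leads to the open-chain triketo ester A1, which carries a preformed 5-O-benzyl chromone on C5'. Forward, a carbonate base in an alcohol and then acid would make the C8a' enolate add to the C4a' ketone, aromatise the ring, and let the C3' hydroxyl close the lactone. The product would be A2, the 5-O-benzyl ether of 18, and hydrogenolysis would finish.
- For: it follows the biosynthetic logic, needs no protecting group on ring C, and builds a carbocycle and a lactone in one flask. On bonds per step it is stronger than step 9, which closes one ring.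
- Against: A1 has four enolisable positions (C8a', C7', C5', C4') and four electrophilic carbonyls. The C4' enolate can close on C8' to an isomeric arene, enol oxygens can close to pyranones, and the C3' hydroxyl can form a six-membered hemiketal at C6'. The branches at C7' and C5' slow the wanted aldol and make A1 long and fragile to assemble. The pyranone is also exposed to alkoxide.
- Comparison: the chromone in A1 must be made first, so the O5/O8a question is moved earlier, not removed. The chosen route takes ring C from an aromatic compound whose pattern is fixed by symmetry and puts its risk into one well-understood acyl transfer.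

Alternative 2: Ring C is divided into a four-carbon unit (C8', C5', C4a', C8a') and a two-carbon unit (C7', C6'). These are the diazo enone A3 and the siloxyalkyne A4. Forward, blue light would trigger a Wolff rearrangement of A3 to a vinylketene. Cycloaddition with A4 would form C7'–C8' and C5'–C6' in a vinylcyclobutenone, and 4π opening, 6π closure (C8'–C8a') and tautomerisation would give phenol A5.
- For: every substituent of ring C is placed by the mechanism, and O6' and O8' are born different (silyl ether and free phenol). On telling these two oxygens apart it is stronger than the chosen route, which needs the tether for it.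
- Against: A5 still lacks C1'. C8a' must be carboxylated next to O8', the lactone closed, and three kinds of protecting group removed, at least four steps after the key step. A3 is a polymerisable 1,1-disubstituted enone with the diazo group on a hindered carbon, and the chromone chromophore is present during irradiation.
- Comparison: ring C is built from acyclic pieces although the same pattern can be bought as 1, and the ring A problem is again untouched. The chosen route is shorter, uses stock reagents, and offers one tether that settles both the O5/O8a and the O6'/O8' question.

Alternative 3: Ring B is cut at C7–C8. The precursor is the keto ester A6, a 3-acyl-2,6-dimethyl-4-pyranone whose side chain holds C5, C6 (bearing the benzyl-protected ring C/D unit through C9) and the ester carbon C7. Forward, three equivalents of a lithium amide would deprotonate C6–H and then the pyranone 2-methyl group (C8). The dienolate would attack C7 and give the 5,7-dihydroxychromone A7. Selective 7-O-methylation and hydrogenolysis would follow.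
- For: ring A and O1 exist before ring B, so the regiochemical problem of chromone closure cannot arise. On this point the alternative is stronger than the chosen strategy, which reaches the same certainty only by putting a tether on and taking it off.
- Against: the first deprotonation at C6 makes the C7 ester part of an enolate and a poor electrophile. The other pyranone methyl group is about as acidic as the one that must react. The lactone and C4' face three equivalents of strong base. Three steps remain after the key step, and A6 needs C-acylation of a pyranone and a ring C benzylic halide.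
- Comparison: in the chosen route the 7-methoxy group and all oxygens come with purchased aromatics, and the only enolate is a ketone enolate next to its electrophile. In place of built-in regiocontrol it offers regiocontrol by a removable silicon bridge at the cost of two steps.

Key step: step 9

Assumption: 5-bromo-1,3-dimethoxy-2-methylbenzene (1) is treated as a catalogue compound.

## Route

Step 1
Reactants: 1 5-bromo-1,3-dimethoxy-2-methylbenzene; 2 (R)-propylene oxide
Product: 4 (2R)-1-(3,5-dimethoxy-4-methylphenyl)propan-2-ol, via arylmagnesium bromide 3 (not isolated)
Conditions: Mg, THF, 50 °C; then CuI (10 mol%), 2 (1.3 equiv), −30 → 0 °C; 1 M HCl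
Reagents that add atoms: none
Why: Copper-catalysed opening of a terminal epoxide by an aryl Grignard reagent takes place at the unsubstituted carbon in SN2 fashion. The C–O bond of the stereocentre is never broken, so 2 delivers C3' as (R).

Step 2
Reactants: 4 (2R)-1-(3,5-dimethoxy-4-methylphenyl)propan-2-ol
Product: 5 (2R)-1-(2-bromo-3,5-dimethoxy-4-methylphenyl)propan-2-ol
Conditions: NBS (1.0 equiv), MeCN, 0 °C
Reagents that add atoms: N-bromosuccinimide, O=C1CCC(=O)N1Br
Why: Electrophilic aromatic bromination. The two open ring positions are equivalent, each ortho to one methoxy group and para to the other, so a single monobromide is expected.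

Step 3
Reactants: 5 (2R)-1-(2-bromo-3,5-dimethoxy-4-methylphenyl)propan-2-ol
Product: 6 (3R)-6,8-dimethoxy-3,7-dimethyl-3,4-dihydro-1H-isochromen-1-one
Conditions: Pd(OAc)2 (5 mol%), Xantphos (10 mol%), CO (1 atm), Et3N (3 equiv), PhMe, 100 °C
Reagents that add atoms: carbon monoxide, [C-]#[O+]
Why: Palladium-catalysed carbonylative lactonisation of a 2-(2-bromoaryl)ethanol: oxidative addition to zerovalent palladium, CO insertion, and capture of the acylpalladium by the side-chain hydroxyl in a six-membered closure. C3' is not involved and keeps its configuration.

Step 4
Reactants: 6 (3R)-6,8-dimethoxy-3,7-dimethyl-3,4-dihydro-1H-isochromen-1-one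
Product: 7 (3R)-6,8-dihydroxy-3,7-dimethyl-3,4-dihydro-1H-isochromen-1-one
Conditions: BBr3 (4 equiv), CH2Cl2, −78 °C → rt; H2O
Reagents that add atoms: none
Why: Lewis-acid cleavage of aryl methyl ethers. The 8'-ether is cleaved first through chelation to the lactone carbonyl and the 6'-ether follows at room temperature; lactone and C3' of dihydroisocoumarins tolerate this reagent.

Step 5
Reactants: 7 (3R)-6,8-dihydroxy-3,7-dimethyl-3,4-dihydro-1H-isochromen-1-one
Product: 8 (3R)-5-[(dimethylamino)methyl]-6,8-dihydroxy-3,7-dimethyl-3,4-dihydro-1H-isochromen-1-one
Conditions: CH2=NMe2 iodide (Eschenmoser's salt, 1.1 equiv), Et3N (1.1 equiv), CH2Cl2, 0 °C → rt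
Reagents that add atoms: N,N-dimethylmethyleneiminium iodide, C=[N+](C)C.[I-]
Why: Mannich aminomethylation of a phenol. C5' is the only unsubstituted ring carbon and is ortho to O6' and para to O8'; the preformed iminium salt keeps free amine away from the lactone.

Step 6
Reactants: 8 (3R)-5-[(dimethylamino)methyl]-6,8-dihydroxy-3,7-dimethyl-3,4-dihydro-1H-isochromen-1-one; 9 2',6'-dihydroxy-4'-methoxyacetophenone
Product: 11 (3R)-5-[(3-acetyl-2,4-dihydroxy-6-methoxyphenyl)methyl]-6,8-dihydroxy-3,7-dimethyl-3,4-dihydro-1H-isochromen-1-one, via o-quinone methide 10 (not isolated)
Conditions: 9 (3 equiv), 1,4-dioxane, 100 °C, slow N2 stream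
Reagents that add atoms: none
Why: Thermal loss of dimethylamine from the ortho-hydroxybenzylamine gives the o-quinone methide, which is trapped by conjugate addition of the phloroglucinol-type ring of 9 and rearomatisation (Friedel–Crafts-type C-benzylation). The two nucleophilic carbons of 9 are equivalent, and its excess suppresses double alkylation.

Step 7
Reactants: 11 (3R)-5-[(3-acetyl-2,4-dihydroxy-6-methoxyphenyl)methyl]-6,8-dihydroxy-3,7-dimethyl-3,4-dihydro-1H-isochromen-1-one; 12 di-tert-butylsilyl bis(trifluoromethanesulfonate)
Product: 13 O5,O6'-(di-tert-butylsilylene) derivative of 11 (eight-membered ring Si–O5–C5–C6–C9–C5'–C6'–O6'), with free hydroxyls at O8a and O8'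
Conditions: 12 (1.05 equiv, slow addition), 2,6-lutidine (3 equiv), CH2Cl2 (5 mM), −78 → 0 °C
Reagents that add atoms: none
Why: Silylation of phenols by a silyl bis(triflate) to a cyclic silylene, here the eight-membered dibenzodioxasilocine type known for 2,2'-methylenebisphenols. O5/O6' is the only pair one silicon can span (O8' is meta to O6', O8a is para to C9), and O8a and O8' are the hydroxyls best placed for six-membered hydrogen bonds to the ketone and the lactone carbonyl. High dilution favours ring closure over oligomers.

Step 8
Reactants: 13 O5,O6'-(di-tert-butylsilylene) derivative of 11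
Product: 14 8a,8'-di-O-acetate of 13 (acetophenone with O5 and O6' bridged by di-tert-butylsilylene and acetates on O8a and O8')
Conditions: Ac2O (5 equiv), pyridine, DMAP (10 mol%), CH2Cl2, rt
Reagents that add atoms: acetic anhydride, CC(=O)OC(C)=O
Why: DMAP-catalysed O-acetylation of the two remaining, carbonyl-chelated phenols. The silylene is inert here and has already taken O5 and O6' out of reach.

Step 9
Reactants: 14 8a,8'-di-O-acetate of 13
Product: 16 5-O,6'-O-(di-tert-butylsilylene) derivative of the 8'-O-acetyl target (ring A closed, silicon bridge and 8'-acetate retained), via 1,3-diketone 15 (not isolated)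
Conditions: LiN(SiMe3)2 (2.5 equiv), THF, −78 → −20 °C; AcOH; then TsOH·H2O (20 mol%), PhMe, 4 Å MS, 60 °C
Reagents that add atoms: none
Why: LiN(SiMe3)2 removes a proton from the acetophenone methyl group, the most acidic C–H of 14, and the lithium enolate attacks the carbonyl of the O8a acetate through a six-membered transition state to form C2–C3; collapse of the tetrahedral alkoxide releases the O8a phenoxide and gives diketone 15, whose deprotonation by further base makes the transfer irreversible (Baker–Venkataraman rearrangement). After the acetic acid quench, catalytic toluenesulfonic acid adds the O8a hydroxyl to the distal C2 carbonyl in a 6-exo-trig closure and the hemiketal dehydrates to the pyranone, forming O1–C2 and ring A. The closest known reaction type is the two-stage conversion of 2-acetoxyacetophenones into 2-methylchromones; the cyclic silylene of a 2,2'-methylenebisphenol is the only added element. No stereocentre is formed, and C3', a non-enolisable carbinol carbon far from the reacting atoms, is untouched. The selectivity needed is the choice of the ring-closing phenol: O5 is held as a silyl ether in the eight-membered ring, so only O8a can add to C2 and only the 6-substituted chromone can arise. The second selectivity is between the two acetates: the enolate reaches the O8a acetate within the molecule but the 8'-acetate only between molecules, which low temperature and dilution disfavour, and any material that loses the 8'-acetate still converges on 18 in the last two steps. The silylene should survive because the amide base is non-nucleophilic, the tert-butyl groups shield silicon, and the acid stage is dry, catalytic and only moderately warm.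

Step 10
Reactants: 16 5-O,6'-O-(di-tert-butylsilylene) derivative of the 8'-O-acetyl target
Product: 17 (3R)-6-hydroxy-5-[(5-hydroxy-7-methoxy-2-methyl-4-oxo-4H-chromen-6-yl)methyl]-3,7-dimethyl-1-oxo-3,4-dihydro-1H-isochromen-8-yl acetate
Conditions: HF·pyridine, pyridine, THF, 0 °C → rt
Reagents that add atoms: none
Why: Fluoride-driven cleavage of the two aryl O–Si bonds, paid for by the strong Si–F bonds, under buffered conditions that leave the aryl acetate, the lactone and the pyranone alone.

Step 11
Reactants: 17 (3R)-6-hydroxy-5-[(5-hydroxy-7-methoxy-2-methyl-4-oxo-4H-chromen-6-yl)methyl]-3,7-dimethyl-1-oxo-3,4-dihydro-1H-isochromen-8-yl acetate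
Product: 18 (3R)-6,8-dihydroxy-5-[(5-hydroxy-7-methoxy-2-methyl-4-oxo-4H-chromen-6-yl)methyl]-3,7-dimethyl-3,4-dihydro-1H-isochromen-1-one
Conditions: K2CO3 (0.2 equiv), MeOH, 0 °C; aq. NH4Cl
Reagents that add atoms: none
Why: Base-catalysed methanolysis of an aryl acetate, which should be far faster than attack on the hindered, electron-rich lactone carbonyl or on the pyranone. C3' cannot epimerise.

## Compound list

1 | 5-bromo-1,3-dimethoxy-2-methylbenzene | COc1cc(Br)cc(OC)c1C | starting material
2 | (R)-propylene oxide | C[C@@H]1CO1 | starting material
3 | (3,5-dimethoxy-4-methylphenyl)magnesium bromide | COc1cc([Mg]Br)cc(OC)c1C | intermediate (not isolated)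
4 | (2R)-1-(3,5-dimethoxy-4-methylphenyl)propan-2-ol | C[C@@H](O)Cc1cc(OC)c(C)c(OC)c1 | intermediate
5 | (2R)-1-(2-bromo-3,5-dimethoxy-4-methylphenyl)propan-2-ol | C[C@@H](O)Cc1cc(OC)c(C)c(OC)c1Br | intermediate
6 | (3R)-6,8-dimethoxy-3,7-dimethyl-3,4-dihydro-1H-isochromen-1-one | C[C@@H]1Cc2cc(OC)c(C)c(OC)c2C(=O)O1 | intermediate
7 | (3R)-6,8-dihydroxy-3,7-dimethyl-3,4-dihydro-1H-isochromen-1-one | C[C@@H]1Cc2cc(O)c(C)c(O)c2C(=O)O1 | intermediate
8 | (3R)-5-[(dimethylamino)methyl]-6,8-dihydroxy-3,7-dimethyl-3,4-dihydro-1H-isochromen-1-one | C[C@@H]1Cc2c(CN(C)C)c(O)c(C)c(O)c2C(=O)O1 | intermediate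
9 | 2',6'-dihydroxy-4'-methoxyacetophenone | CC(=O)c1c(O)cc(OC)cc1O | starting material
10 | (3R)-8-hydroxy-3,7-dimethyl-5-methylidene-3,4-dihydro-1H-isochromene-1,6(5H)-dione (o-quinone methide) | C=C1C(=O)C(C)=C(O)C2=C1C[C@@H](C)OC2=O | intermediate (not isolated)
11 | (3R)-5-[(3-acetyl-2,4-dihydroxy-6-methoxyphenyl)methyl]-6,8-dihydroxy-3,7-dimethyl-3,4-dihydro-1H-isochromen-1-one | CC(=O)c1c(O)cc(OC)c(Cc2c(O)c(C)c(O)c3c2C[C@@H](C)OC3=O)c1O | intermediate
12 | di-tert-butylsilyl bis(trifluoromethanesulfonate) | CC(C)(C)[Si](OS(=O)(=O)C(F)(F)F)(OS(=O)(=O)C(F)(F)F)C(C)(C)C | starting material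
13 | O5,O6'-(di-tert-butylsilylene) derivative of 11, hydroxyls at O8a and O8' free | CC(=O)c1c(O)cc(OC)c2c1O[Si](C(C)(C)C)(C(C)(C)C)Oc1c(C)c(O)c3c(c1C2)C[C@@H](C)OC3=O | intermediate
14 | 8a,8'-di-O-acetate of 13 | CC(=O)c1c(OC(C)=O)cc(OC)c2c1O[Si](C(C)(C)C)(C(C)(C)C)Oc1c(C)c(OC(C)=O)c3c(c1C2)C[C@@H](C)OC3=O | intermediate
15 | 1,3-diketone from acyl transfer (acetoacetyl group on C4a, free O8a hydroxyl, silylene and 8'-acetate retained) | CC(=O)CC(=O)c1c(O)cc(OC)c2c1O[Si](C(C)(C)C)(C(C)(C)C)Oc1c(C)c(OC(C)=O)c3c(c1C2)C[C@@H](C)OC3=O | intermediate (not isolated)
16 | 5-O,6'-O-(di-tert-butylsilylene) derivative of the 8'-O-acetyl target | Cc1cc(=O)c2c(o1)cc(OC)c1c2O[Si](C(C)(C)C)(C(C)(C)C)Oc2c(C)c(OC(C)=O)c3c(c2C1)C[C@@H](C)OC3=O | intermediate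
17 | (3R)-6-hydroxy-5-[(5-hydroxy-7-methoxy-2-methyl-4-oxo-4H-chromen-6-yl)methyl]-3,7-dimethyl-1-oxo-3,4-dihydro-1H-isochromen-8-yl acetate | COc1cc2oc(C)cc(=O)c2c(O)c1Cc1c(O)c(C)c(OC(C)=O)c2c1C[C@@H](C)OC2=O | intermediate
18 | (3R)-6,8-dihydroxy-5-[(5-hydroxy-7-methoxy-2-methyl-4-oxo-4H-chromen-6-yl)methyl]-3,7-dimethyl-3,4-dihydro-1H-isochromen-1-one | COc1cc2oc(C)cc(=O)c2c(O)c1Cc1c(O)c(C)c(O)c2c1C[C@@H](C)OC2=O | target

## Step count and least certain steps

Total: 11 steps. Longest linear sequence: 11 steps (1 to 18); 9 and 12 enter as purchased compounds in steps 6 and 7.

Step 9 (key step). The aryl O–Si bonds may be cleaved during the acid stage. O5 would then be free to compete with O8a for C2, and regiocontrol would be lost. The acetyl group on O8' may also be transferred between molecules or removed by excess base. The fallback sets out from 13 and comes back at 18. The ketone methyl group of 13 is condensed with N,N-dimethylacetamide dimethyl acetal (PhMe, 90 °C) to the (E)-enaminone F1. Warming F1 in AcOH adds the O8a hydroxyl to the β-carbon and expels dimethylamine, giving the silylene-bridged chromone with free 8'-hydroxyl F2. HF·pyridine then gives 18 directly. The same two bonds are formed under the same tether control, but without strong base, strong acid or acetates.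

Step 7. The first Si–O bond may form at O8a, the least hindered hydroxyl, or at O8'. The resulting silyl triflate cannot close a ring and ends as open-chain or oligomeric silyl ethers. The fallback sets out from 9 and 8 and comes back at 13. It removes O8a from the competition before silicon is introduced:
- Mono-O-benzylation of 9 (BnBr, K2CO3, acetone) gives 1-[2-(benzyloxy)-6-hydroxy-4-methoxyphenyl]ethan-1-one F3; the second hydroxyl is chelated and should stay free.
- F3 is C-benzylated by 8 as in step 6, expected ortho to the free hydroxyl, to give the O8a-benzyl triphenol F4.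
- 12 then bridges O5 and O6', the only pair it can span, to give the silylene benzyl ether F5.
- Hydrogenolysis (H2, Pd/C, EtOAc) gives 13.

This costs two more steps and makes the site of C-benzylation of F3 a point to check, which is why it is not the main route.

Step 6. Elimination of dimethylamine from 8 may be slow, because the lactone carbonyl para to O6' makes the quinone methide electron-poor. The liberated amine may open the lactone, 10 may dimerise, and 9 may be alkylated twice. The fallback sets out from 8 and comes back at 11. Exhaustive N-methylation (MeI, MeCN, rt) gives the benzylic trimethylammonium iodide F6. With 9 (3 equiv) and K2CO3 in MeCN at room temperature, F6 loses trimethylamine to give 10 without heating, and 10 is trapped to 11.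

Step 3. Oxidative addition into the doubly ortho-substituted, electron-rich C–Br bond may be slow, and reduction of the C–Br bond may take over. The fallback sets out from 5 and comes back at 6. n-BuLi (2.2 equiv, THF, −78 °C) forms the alkoxide and exchanges bromine for lithium. CO2 and an HCl work-up give 6-[(2R)-2-hydroxypropyl]-2,4-dimethoxy-3-methylbenzoic acid F7, which lactonises to 6 with TsOH in refluxing PhMe.

## Further compounds

F1 | step 9 | (E)-enaminone of 13 (acetyl group converted into C(=O)CH=C(CH3)NMe2) | CN(C)/C(C)=C/C(=O)c1c(O)cc(OC)c2c1O[Si](C(C)(C)C)(C(C)(C)C)Oc1c(C)c(O)c3c(c1C2)C[C@@H](C)OC3=O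
F2 | step 9 | silylene-bridged chromone with free 8'-hydroxyl (16 without its acetyl group) | Cc1cc(=O)c2c(o1)cc(OC)c1c2O[Si](C(C)(C)C)(C(C)(C)C)Oc2c(C)c(O)c3c(c2C1)C[C@@H](C)OC3=O
F3 | step 7 | 1-[2-(benzyloxy)-6-hydroxy-4-methoxyphenyl]ethan-1-one | CC(=O)c1c(O)cc(OC)cc1OCc1ccccc1
F4 | step 7 | O8a-benzyl ether of 11 | CC(=O)c1c(OCc2ccccc2)cc(OC)c(Cc2c(O)c(C)c(O)c3c2C[C@@H](C)OC3=O)c1O
F5 | step 7 | O8a-benzyl ether of 13 | CC(=O)c1c(OCc2ccccc2)cc(OC)c2c1O[Si](C(C)(C)C)(C(C)(C)C)Oc1c(C)c(O)c3c(c1C2)C[C@@H](C)OC3=O
F6 | step 6 | N-methyl quaternary ammonium iodide of 8 | C[C@@H]1Cc2c(C[N+](C)(C)C)c(O)c(C)c(O)c2C(=O)O1.[I-]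
F7 | step 3 | 6-[(2R)-2-hydroxypropyl]-2,4-dimethoxy-3-methylbenzoic acid | C[C@@H](O)Cc1cc(OC)c(C)c(OC)c1C(=O)O
A1 | alternative 1 | open-chain triketo methyl ester carrying the 5-O-benzyl chromone on C5' | COC(=O)CC(=O)C(C)C(=O)C(Cc1c(OC)cc2oc(C)cc(=O)c2c1OCc1ccccc1)C(=O)C[C@@H](C)O
A2 | alternative 1 | 5-O-benzyl ether of the target | COc1cc2oc(C)cc(=O)c2c(OCc3ccccc3)c1Cc1c(O)c(C)c(O)c2c1C[C@@H](C)OC2=O
A3 | alternative 2 | diazo enone carrying the 5-O-benzyl chromone and the silyl-protected side chain | C=C(C[C@@H](C)O[Si](C)(C)C(C)(C)C)C(=O)C(=[N+]=[N-])Cc1c(OC)cc2oc(C)cc(=O)c2c1OCc1ccccc1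
A4 | alternative 2 | 1-(triisopropylsiloxy)propyne | CC#CO[Si](C(C)C)(C(C)C)C(C)C
A5 | alternative 2 | ring C phenol with 6'-O-triisopropylsilyl group and unsubstituted C8a' | COc1cc2oc(C)cc(=O)c2c(OCc3ccccc3)c1Cc1c(O[Si](C(C)C)(C(C)C)C(C)C)c(C)c(O)cc1C[C@@H](C)O[Si](C)(C)C(C)(C)C
A6 | alternative 3 | methyl 3-(2,6-dimethyl-4-oxo-4H-pyran-3-yl)-3-oxopropanoate alkylated at C2 with the 6',8'-dibenzyloxy ring C/D benzyl unit | COC(=O)C(Cc1c(OCc2ccccc2)c(C)c(OCc2ccccc2)c2c1C[C@@H](C)OC2=O)C(=O)c1c(C)oc(C)cc1=O
A7 | alternative 3 | 7-O-demethyl target as its 6',8'-dibenzyl ether | Oc1cc2oc(C)cc(=O)c2c(O)c1Cc1c(OCc3ccccc3)c(C)c(OCc3ccccc3)c2c1C[C@@H](C)OC2=O
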